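Everything rests on closing the cyclohexa-2,5-diene ring last, at its enol-ether double bond C2(OMe)=C3, by ring-closing metathesis. The precursor is an acyclic triene in which the Z-trisubstituted C5=C6 alkene holds C1 (acetoxy, carrying a 1-methoxyvinyl group) and C4 (free carbinol, carrying a vinyl group) cis; it already bears all three stereocentres and both acetates. The step exploits the enol ether C2=C3 lying between the stereogenic allylic carbons C1 and C4: it forms from two terminal alkenes without touching either centre, so one neutral operation delivers ring and enol ether and the acid-labile, aromatisation-prone dienol appears only at the end. Alkene geometry comes from hydroxyl-directed trans-hydroalumination–iodination and a stereoretentive Nozaki–Hiyama–Kishi coupling.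

Key step: step 11

Remark: in the two ligand-controlled additions (steps 4 and 8) the ligand antipode is the one that gives the facial sense named in the Why line; ring locants follow the name of 18, chain locants those of the icosa-1,4-diene.

Step 1
Reactants: 1 (R)-epichlorohydrin; 2 dodecylmagnesium bromide
Product: 3 (R)-1-chloropentadecan-2-ol
Conditions: CuI (10 mol %), THF, −40 → 0 °C; aq. NH4Cl
Reagents that add atoms: none
Why: Copper-catalysed Grignard opening of the epoxide at its CH2 terminus (SN2) leaves the purchased stereocentre untouched and keeps the chloride for the next step.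

Step 2
Reactants: 3
Product: 5 (R)-heptadec-1-yn-4-ol, via (R)-1,2-epoxypentadecane 4 (not isolated)
Conditions: LiC≡CH·H2NCH2CH2NH2 (3 equiv), DMSO, 0 °C → rt
Reagents that add atoms: lithium acetylide (ethylenediamine complex), [Li]C#C
Why: Base-induced closure of the chlorohydrin to the epoxide (displacement at CH2Cl, configuration retained) is followed in the same flask by SN2 opening at the terminal carbon by the acetylide (epoxide alkynylation).

Step 3
Reactants: 5
Product: 6 (R)-4-[(triethylsilyl)oxy]heptadec-1-yne
Conditions: Et3SiCl, imidazole, CH2Cl2, 0 °C → rt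
Reagents that add atoms: chlorotriethylsilane, CC[Si](CC)(CC)Cl
Why: Silyl ether formation; the triethylsilyl group shields the hydroxyl from the organozinc and hydride steps and can later be cleaved selectively beside a tert-butyldimethylsilyl ether.

Step 4
Reactants: 6 (R)-4-[(triethylsilyl)oxy]heptadec-1-yne; 7 acrolein
Product: 8 (3S,7R)-7-[(triethylsilyl)oxy]icos-1-en-4-yn-3-ol
Conditions: Me2Zn (3 equiv), ProPhenol ligand 2,6-bis{[2-(hydroxydiphenylmethyl)pyrrolidin-1-yl]methyl}-4-methylphenol (10 mol %), Ph3PO (20 mol %), toluene, 0 °C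
Reagents that add atoms: none
Why: Catalytic enantioselective 1,2-addition of the alkynylzinc formed in situ to the enal under dinuclear zinc–aminoalcohol catalysis; the ligand antipode that directs attack to the Re face of acrolein sets the (3S) carbinol.

Step 5
Reactants: 8
Product: 9 (3S,4Z,7R)-5-iodo-7-[(triethylsilyl)oxy]icosa-1,4-dien-3-ol
Conditions: NaAlH2(OCH2CH2OMe)2 (Red-Al), THF, 0 °C → rt; EtOAc; then I2, −78 → 0 °C
Reagents that add atoms: iodine, II
Why: Alkoxide-directed trans-hydroalumination of the propargylic alcohol places hydride on C4 and aluminium on C5, and iodinolysis with retention gives the (Z)-alkenyl iodide with iodine cis to the carbinol carbon; the isolated vinyl group and the silyl ether are inert.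

Step 6
Reactants: 9
Product: 11 (3S,4Z,7R)-3-[(tert-butyldimethylsilyl)oxy]-5-iodoicosa-1,4-dien-7-ol, via bis-silyl ether 10 (not isolated)
Conditions: t-BuMe2SiOTf, 2,6-lutidine, CH2Cl2, −78 °C; then MeOH, camphorsulfonic acid, −10 °C
Reagents that add atoms: tert-butyldimethylsilyl trifluoromethanesulfonate, CC(C)(C)[Si](C)(C)OS(=O)(=O)C(F)(F)F
Why: Silylation of the allylic hydroxyl followed by acid-catalysed methanolysis, in which the less hindered triethylsilyl ether is cleaved much faster than the tert-butyldimethylsilyl ether (selective desilylation), exchanges which oxygen is masked.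

Step 7
Reactants: 12 methoxyacetaldehyde; 13 formaldehyde
Product: 14 2-methoxyacrolein (2-methoxyprop-2-enal)
Conditions: aq. HCHO, pyrrolidine (10 mol %), propionic acid (10 mol %), i-PrOH, 45 °C; distillation
Reagents that add atoms: none
Why: Amine-catalysed Mannich condensation with formaldehyde and elimination of the amine (α-methylenation of an aldehyde) should give the 2-alkoxyacrolein, to be used as a freshly distilled solution.

Step 8
Reactants: 11 (3S,4Z,7R)-3-[(tert-butyldimethylsilyl)oxy]-5-iodoicosa-1,4-dien-7-ol; 14 2-methoxyacrolein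
Product: 15 (3S,4Z,7R)-3-[(tert-butyldimethylsilyl)oxy]-5-[(1S)-1-hydroxy-2-methoxyprop-2-en-1-yl]icosa-1,4-dien-7-ol
Conditions: CrCl2 (4 equiv), NiCl2 (2 mol %), chiral N-[2-(4-isopropyl-4,5-dihydro-1,3-oxazol-2-yl)-6-methylphenyl]methanesulfonamide (4.4 equiv), Et3N, THF, rt
Reagents that add atoms: none
Why: Nozaki–Hiyama–Kishi coupling, in which nickel inserts into the C–I bond, transmetallation to trivalent chromium retains the Z geometry and the alkenylchromium adds 1,2 to the enal; the chromium-bound oxazoline sulfonamide (antipode for Si-face attack on 14) sets the (1S) carbinol, and the free hydroxyl, silyl ether and enol ether are tolerated.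

Step 9
Reactants: 15
Product: 16 (3S,4Z,7R)-5-[(1S)-1-acetoxy-2-methoxyprop-2-en-1-yl]-3-[(tert-butyldimethylsilyl)oxy]icosa-1,4-dien-7-yl acetate
Conditions: Ac2O, pyridine, DMAP (cat.), CH2Cl2, 0 °C → rt
Reagents that add atoms: acetic anhydride, CC(=O)OC(C)=O
Why: Nucleophile-catalysed esterification of both secondary hydroxyls; the basic medium leaves the enol ether and the silyl ether intact.

Step 10
Reactants: 16
Product: 17 (3S,4Z,7R)-5-[(1S)-1-acetoxy-2-methoxyprop-2-en-1-yl]-3-hydroxyicosa-1,4-dien-7-yl acetate
Conditions: Bu4NF, AcOH (1:1), THF, 0 °C → rt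
Reagents that add atoms: none
Why: Fluoride-mediated desilylation, buffered with acetic acid so that no free alkoxide can trigger acetyl migration and no acid strong enough to hydrolyse the enol ether is present.

Step 11
Reactants: 17
Product: 18 (1S,4R)-6-[(2R)-2-acetoxypentadecyl]-4-hydroxy-2-methoxycyclohexa-2,5-dien-1-yl acetate
Conditions: second-generation Grubbs catalyst RuCl2(=CHPh)(PCy3)(H2IMes) (5 mol %), 2,6-dichloro-1,4-benzoquinone (10 mol %), CH2Cl2 (5 mM, degassed), 40 °C
Reagents that add atoms: none
Why: The ruthenium benzylidene exchanges with the only monosubstituted alkene, the vinyl group on the carbinol carbon, and the new alkylidene undergoes intramolecular [2+2] cycloaddition with the 1,1-disubstituted 1-methoxyvinyl group; cycloreversion of the ruthenacyclobutane releases the C2=C3 enol ether and Ru=CH2, which loses ethene on the next turnover (Chauvin mechanism). The closest known reaction type is enol ether–olefin ring-closing metathesis with N-heterocyclic-carbene ruthenium catalysts, established for five- to seven-membered cyclic enol ethers. The six-membered carbocycle closes by ring-closing metathesis of a 1,7-diene whose internal Z alkene (C5=C6) already holds the two reacting termini cis. No stereocentre is created and C1, C4 and the side-chain centre are not touched, so the cis-1,4 relation in the ring is that of the precursor. The step needs initiation at the vinyl group (loading the metal onto the enol ether would give an inert alkoxycarbene) and an inert trisubstituted alkene, both secured by the substitution pattern, and it must not isomerise the allylic alcohol, for which the benzoquinone scavenges ruthenium hydrides. Neutral, dilute conditions should keep the bis-allylic alcohol from ionising and aromatising.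

Compound list
1 | (R)-epichlorohydrin | ClC[C@H]1CO1 | starting material
2 | dodecylmagnesium bromide | CCCCCCCCCCCC[Mg]Br | starting material
3 | (R)-1-chloropentadecan-2-ol | CCCCCCCCCCCCC[C@H](CCl)O | intermediate
4 | (R)-1,2-epoxypentadecane | CCCCCCCCCCCCC[C@H]1OC1 | intermediate
5 | (R)-heptadec-1-yn-4-ol | CCCCCCCCCCCCC[C@H](CC#C)O | intermediate
6 | (R)-4-[(triethylsilyl)oxy]heptadec-1-yne | CCCCCCCCCCCCC[C@H](CC#C)O[Si](CC)(CC)CC | intermediate
7 | acrolein | C=CC=O | starting material
8 | (3S,7R)-7-[(triethylsilyl)oxy]icos-1-en-4-yn-3-ol | CCCCCCCCCCCCC[C@H](CC#C[C@@H](O)C=C)O[Si](CC)(CC)CC | intermediate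
9 | (3S,4Z,7R)-5-iodo-7-[(triethylsilyl)oxy]icosa-1,4-dien-3-ol | CCCCCCCCCCCCC[C@H](C/C(I)=C/[C@@H](O)C=C)O[Si](CC)(CC)CC | intermediate
10 | (3S,4Z,7R)-3-[(tert-butyldimethylsilyl)oxy]-5-iodo-7-[(triethylsilyl)oxy]icosa-1,4-diene (bis-silyl ether) | CCCCCCCCCCCCC[C@H](C/C(I)=C/[C@@H](O[Si](C)(C)C(C)(C)C)C=C)O[Si](CC)(CC)CC | intermediate
11 | (3S,4Z,7R)-3-[(tert-butyldimethylsilyl)oxy]-5-iodoicosa-1,4-dien-7-ol | CCCCCCCCCCCCC[C@H](C/C(I)=C/[C@@H](O[Si](C)(C)C(C)(C)C)C=C)O | intermediate
12 | methoxyacetaldehyde | COCC=O | starting material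
13 | formaldehyde | C=O | starting material
14 | 2-methoxyacrolein (2-methoxyprop-2-enal) | COC(=C)C=O | intermediate
15 | (3S,4Z,7R)-3-[(tert-butyldimethylsilyl)oxy]-5-[(1S)-1-hydroxy-2-methoxyprop-2-en-1-yl]icosa-1,4-dien-7-ol | CCCCCCCCCCCCC[C@H](C/C(=C/[C@@H](O[Si](C)(C)C(C)(C)C)C=C)[C@H](O)C(OC)=C)O | intermediate
16 | (3S,4Z,7R)-5-[(1S)-1-acetoxy-2-methoxyprop-2-en-1-yl]-3-[(tert-butyldimethylsilyl)oxy]icosa-1,4-dien-7-yl acetate | CCCCCCCCCCCCC[C@H](C/C(=C/[C@@H](O[Si](C)(C)C(C)(C)C)C=C)[C@H](OC(C)=O)C(OC)=C)OC(C)=O | intermediate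
17 | (3S,4Z,7R)-5-[(1S)-1-acetoxy-2-methoxyprop-2-en-1-yl]-3-hydroxyicosa-1,4-dien-7-yl acetate | CCCCCCCCCCCCC[C@H](C/C(=C/[C@@H](O)C=C)[C@H](OC(C)=O)C(OC)=C)OC(C)=O | intermediate
18 | (1S,4R)-6-[(2R)-2-acetoxypentadecyl]-4-hydroxy-2-methoxycyclohexa-2,5-dien-1-yl acetate | CCCCCCCCCCCCC[C@H](CC1=C[C@@H](O)C=C(OC)[C@H]1OC(C)=O)OC(C)=O | target

Total step count: 11. Longest linear sequence: 10 steps (steps 1–6 and 8–11; step 7 is a one-step side branch).

Steps most likely to fail

Step 11 (key step). The free bis-allylic alcohol may be isomerised to a ketone by ruthenium hydrides, or the product may lose water or acetic acid and aromatise while the slow closure onto the hindered enol ether proceeds. The fallback sets out from 16 and runs the metathesis on the silyl ether with the second-generation Hoveyda–Grubbs catalyst RuCl2(=CH-C6H4-2-OiPr)(H2IMes) in toluene at 60 °C, which should give (1S,4R)-6-[(2R)-2-acetoxypentadecyl]-4-[(tert-butyldimethylsilyl)oxy]-2-methoxycyclohexa-2,5-dien-1-yl acetate F1. Buffered Bu4NF/AcOH at 0 °C then removes the silyl group and the route is rejoined at 18.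

Step 8. Facial selection at the new carbinol carbon may be poor, and addition of the hindered trisubstituted alkenylchromium may be slow enough for the enal to oligomerise. The fallback sets out from 11 and 14 and couples them without ligand (CrCl2, NiCl2 cat., DMSO) to the epimeric mixture (3S,4Z,7R)-3-[(tert-butyldimethylsilyl)oxy]-5-[(1RS)-1-hydroxy-2-methoxyprop-2-en-1-yl]icosa-1,4-dien-7-ol F2. MnO2 in CH2Cl2 oxidises only the doubly allylic hydroxyl, giving the dienone (3S,4Z,7R)-3-[(tert-butyldimethylsilyl)oxy]-5-(2-methoxyacryloyl)icosa-1,4-dien-7-ol F3. Corey–Bakshi–Shibata reduction (2-methyl-oxazaborolidine antipode for hydride delivery to the Re face, catecholborane, toluene, −78 °C) then sets the carbinol by reagent control, and the route is rejoined at 15.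

Step 4. Enantioface selection on the small enal may be low, and acrolein may polymerise under the zinc conditions. The fallback sets out from 6, which is deprotonated with butyllithium (THF, −78 °C) and added to acrolein to give the C3-epimeric mixture (3RS,7R)-7-[(triethylsilyl)oxy]icos-1-en-4-yn-3-ol F4. Acylation with vinyl acetate and Burkholderia cepacia lipase (hexane, rt) should, by the usual size rule for secondary alcohols, convert the (3R)-epimer into (3R,7R)-7-[(triethylsilyl)oxy]icos-1-en-4-yn-3-yl acetate F5. The unreacted (3S)-alcohol, separated by chromatography, is 8.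

Further compounds
F1 | step 11 | (1S,4R)-6-[(2R)-2-acetoxypentadecyl]-4-[(tert-butyldimethylsilyl)oxy]-2-methoxycyclohexa-2,5-dien-1-yl acetate | CCCCCCCCCCCCC[C@H](CC1=C[C@@H](O[Si](C)(C)C(C)(C)C)C=C(OC)[C@H]1OC(C)=O)OC(C)=O
F2 | step 8 | (3S,4Z,7R)-3-[(tert-butyldimethylsilyl)oxy]-5-[(1RS)-1-hydroxy-2-methoxyprop-2-en-1-yl]icosa-1,4-dien-7-ol | CCCCCCCCCCCCC[C@H](C/C(=C/[C@@H](O[Si](C)(C)C(C)(C)C)C=C)C(O)C(OC)=C)O
F3 | step 8 | (3S,4Z,7R)-3-[(tert-butyldimethylsilyl)oxy]-5-(2-methoxyacryloyl)icosa-1,4-dien-7-ol | CCCCCCCCCCCCC[C@H](C/C(=C/[C@@H](O[Si](C)(C)C(C)(C)C)C=C)C(=O)C(OC)=C)O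
F4 | step 4 | (3RS,7R)-7-[(triethylsilyl)oxy]icos-1-en-4-yn-3-ol | CCCCCCCCCCCCC[C@H](CC#CC(O)C=C)O[Si](CC)(CC)CC
F5 | step 4 | (3R,7R)-7-[(triethylsilyl)oxy]icos-1-en-4-yn-3-yl acetate | CCCCCCCCCCCCC[C@H](CC#C[C@H](OC(C)=O)C=C)O[Si](CC)(CC)CC
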